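At 12 d the dusk flask is read. What will it show?

| flask | solid substrate | partner | remark | time |
|---|---|---|---|---|
| dusk | 0.020 M | 1.1 equiv (fed, over 2.0 h) | the very flask that is asked about, followed so far; the fed solution adds 0.10 times the starting volume |  |
| autumn | 0.030 M | 1.1 equiv (fed, over 2.0 h) | run made earlier; the fed solution adds 0.10 times the starting volume |  |
| flask | 0.020 M | 1.10 equiv (fed, over 2.0 h) | the fed solution adds 0.10 times the starting volume | 12 d |

| run | time / d | target / % | solid substrate / % |
|---|---|---|---|
| dusk | 0.208 | 30.8 | 68.9 |
| dusk | 0.333 | 48.8 | 50.5 |
| dusk | 0.417 | 60.9 | 39.0 |
| dusk | 0.625 | 91.8 | 7.5 |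
| dusk | 1.04 | 100.9 | 0 |
| dusk | 1.67 | 100.7 | 0 |
| dusk | 2.50 | 99.7 | 0 |
| autumn | 0.417 | 41.0 | 58.5 |
| autumn | 1.25 | 100.1 | 0 |
| autumn | 2.50 | 99.4 | 0 |
| autumn | 4.00 | 99.3 | 0.5 |
| autumn | 5.00 | 100.6 | 0 |
| autumn | 6.00 | 99.4 | 0 |
| autumn | 8.00 | 100.7 | 0 |

(standard deviation of a reading: 0.5 percentage points)

- every charge counts on the volume at the start, and the solution that is fed holds the whole dose
- solid, in amounts per volume of the solution: solid substrate
- at the start none of the solid substrate is in solution
- what has only dissolved of solid substrate counts as not reacted
- the reaction counts as stopped when no species that holds the solid substrate changes by six tenths of a point or more over the second half of the time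

- the state of affairs at 12 d: stopped, and by what, or still going (for what has run out or reacted, a solid counts together with what of it has only dissolved) (all of the solid substrate has reacted / the partner has run out first / it is still moving / forward and back rates have come level)
- the target standing at 12 d, as a percentage of the solid substrate charged

Is solid substrate left by then? The dusk run reads 7.5% at 0.625 d and 0% at 1.04 d, and 12 d lies far beyond that.

Could the partner stop the dusk flask first? Take the margin, the partner charged minus one equivalent, here 0.100 equiv. If one partner goes into each target, a positive margin makes the solid substrate the limiting reagent, so I reckon target near 100 percent and compute just the correction: a share 9.09% of the partner charge stays unused, in whatever form.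

But you assumed one partner per substrate. What if it takes two? Then 1.10 equiv caps target at 55.0%, and the dusk run read 100.9%.

Does target fade afterwards? The autumn run reads 100.1% at 1.25 d and 100.7% at 8.00 d, a difference near the scatter of 0.5 percentage points. The last 4.00 d before the reading lie beyond any run.

The forecast says all of the solid substrate has reacted, with target 100%: “Partner is in 10% excess, so it does not run out.” My reckoning gives the same target.

The flask gives all of the solid substrate has reacted, with target 99.9%.

    partner ⇌ dormant form (K = 0.440, k = 0.00690 min⁻¹)
    starting material + target → side product (k = 0.0420 M⁻¹ min⁻¹)
    starting material ⇌ reactive form, settled at all times (K = 0.450)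
    solid substrate ⇌ starting material, rate k4*(cs4 - [starting material]) while solid is left; crystals form when [starting material] > cs4 (solubility = 3.10 mM, k = 0.00610 min⁻¹)
    partner + reactive form → target (k = 630 M⁻¹ min⁻¹)

In the dusk flask at 12 d, partner stands at 6.34% of its charge and dormant form at 2.79% of it, on the final volume. Together that is 9.13%, against the 9.09% reckoned from the margin. A neighbour charged with 0.660 equiv has a negative margin, short by 0.340 equiv. If each unpartnered starting material takes one target into side product, target comes to 32.0%. At 12 d that neighbour holds 33.1% target and 65.8% side product, each side product counted twice, with partner at 0%.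

The earlier runs and the new flask are calculated on assumed constants; the scatter is artificial.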